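**Structural features**

The target 17 is a linear pentaphlorethol: five benzene rings A to E joined only by four diaryl ether oxygens, O1 (A–B), O2 (B–C), O3 (C–D) and O4 (D–E). Ring A is a 3,5-dihydroxyphenyl group and ring E a 2,4,6-trihydroxyphenyl group. Rings B and D are ortho-linked: C1 and C6 carry the ether oxygens, C2 and C4 carry hydroxyls. Ring C is para-linked through C1 and C4 with hydroxyls at C2 and C6. There is no stereocentre and no configurationally stable axis, so only constitution has to be controlled. The eleven free phenols make the compound very electron-rich and air-sensitive, above all in base, where the 4-aryloxyphenol units can go to quinones; the hydroxyls must stay masked until the last step. The real difficulty is placing fifteen oxygens on five rings without symmetry, and forming four ether bonds of which every oxygen-bearing carbon C1 of rings B, C, D and E lies between two other oxygen substituents. The key step uses the fact that in the nonamethyl ether 14, which lacks the C4 oxygens of rings B and D, C4–H of ring B and C4–H of ring D are the only two of thirteen aromatic C–H bonds with no ortho substituent.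

**Logic of the disconnections**

17 to 16: the nine O–CH3 bonds are cut. Methyl is kept as the mask because it adds no accessible aromatic C–H (benzyl groups would be borylated in the key step) and survives carbonate and fluoride at 110 °C, peracid, copper and iridium. The gain is that every earlier compound is a neutral, chromatographable ether. The demand is that BBr3 cleaves nine aryl methyl ethers and leaves the four diaryl ethers, which have no sp3 carbon for bromide to attack.

16 to 14 (through 15): the two C4–O bonds of rings B and D are cut. This turns both rings into 1,2,3-trioxygenated rings, which come from a fluoroaldehyde with a single methoxy group and so from a better SNAr electrophile, and it lets both oxygens enter in one operation. The gain is two oxygen functions fewer throughout the assembly. The demand is a double C–H borylation that is complete at both rings and touches no other C–H, followed by an oxidation that spares the electron-rich ethers.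

14 to 12 and 13: the O1–C1 bond to ring A is cut. Ring A has no activating group for SNAr, so an oxidative copper coupling with the boronic acid is used. The gain is a commercial ring A unit. The demand is O-arylation of a phenol flanked by a methoxy and an aryloxy group.

12 to 10 (through 11), then 10 to 9 and 2: the C1 hydroxyl of ring B is traced to a formyl group and the O2–C6 bond of ring B is cut. The formyl group first activates the ortho fluorine and then becomes the oxygen of the next nucleophile, so the position of the aldehyde fixes the substitution pattern. The gain is one ring per cycle from a commercial block. The demand is attack by a 2,6-dimethoxyphenoxide and aryl (not hydride) migration in the Baeyer–Villiger step.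

9 to 7 (through 8), then 7 to 5 and 6: the same pair of operations, cutting the O3–C4 bond of ring C para to the formyl group. The gain is the para-linked ring with both flanking methoxy groups in place. The demand is SNAr at a fluoride whose activating aldehyde is weakened by two ortho methoxy groups.

5 to 3 (through 4), then 3 to 1 and 2: the same pair again, cutting the O4–C6 bond of ring D. This ends at the commercial compounds 1 and 2. The demand is exclusion of air, since the phenoxide of 1 is easily oxidised.

**Other disconnections considered**

Alternative 1: The cut runs through ring E: its C2–C3 and C5–C6 bonds are opened. C1, C2 and C6 then come from the malonate unit of the tetramer aryloxymalonate A1, which already carries O4 on the malonate carbon, and C3 to C5 come from dimethyl 1,3-acetonedicarboxylate A2. In the forward step an alkoxide base would cause a Claisen acylation of the enolate of A2 by one ester of A1 and then a Dieckmann-type acylation by the other. Enolisation of the cyclic trione would give the phloroglucinol diester A3; ester hydrolysis with double decarboxylation would follow before the final demethylation.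
- In its favour: the 2,4,6-oxygen pattern of ring E arises from three carbonyl carbons, so no aromatic regiochemistry has to be controlled for that ring. The reaction type is the classical malonate route to phloroglucinols and needs no transition metal.
- Against it here: A1 still holds three of the four ether bonds, with rings B and D fully oxygenated, so the hard part is untouched and its SNAr steps would use less electrophilic dimethoxy fluoroaldehydes. The malonate C–H of A1 is the most acidic site and its enolate is a poor acyl donor, while A2 self-condenses under the same base. Ring E is available ready-made as 1.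
- Comparison: structurally it settles one ring and one ether oxygen, where the chosen plan settles two oxygens on two rings. Mechanistically it depends on reversible carbonyl condensations with competing pathways, where the chosen step depends on a steric preference built into the substrate. In step count it adds malonate formation, annulation and decarboxylation to a tetramer synthesis of about six steps, so it is longer than nine. It is the equal or the better of the chosen plan in two respects: it needs no iridium and raises no C–H selectivity question, and it leaves eight methyl ethers for the last step, not nine.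

Alternative 2: The two ether bonds of the central ring, O3–C4 and O2–C1 of ring C, are cut. The pieces are the D–E phenol A5, the A–B phenol A6 and the hexafluorophosphate salt A4, in which a cyclopentadienylruthenium cation is η6-bound to 2,5-dichloro-1,3-dimethoxybenzene. In the forward step the phenoxide of A5 would displace the unhindered chloride (C4 of ring C), and the phenoxide of A6 would then displace the chloride between the two methoxy groups (C1), giving the pentamer complex A7. Photolytic release of the arene would give the undecamethyl ether A8, and global demethylation would give 17.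
- In its favour: the assembly is convergent (two dimers on one linchpin). Coordination to the cationic metal makes even a dimethoxy chloroarene electrophilic, so ring C needs no formyl group and no Baeyer–Villiger step. All oxygens are carried from the start.
- Against it here: ruthenium is used in stoichiometric amount. The second displacement occurs at a carbon flanked by two methoxy groups on a ring made more electron-rich by the first aryloxy group. The order of the two displacements must be complete, or symmetrical bis-adducts form. A5 and A6 each need their own synthesis from fully oxygenated rings, and A6 has O1 on the middle carbon of ring B, which an SNAr/Baeyer–Villiger cycle from the ring A side cannot deliver. Eleven methyl ethers must be cleaved at the end.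
- Comparison: on structure it is the better plan in convergence, with a longest linear sequence of about five steps against nine; the total step count is about equal. On mechanism, addition–elimination through η5-cyclohexadienyl complexes is dependable for phenoxides, but the risk sits in one pot with two hindered substitutions; the chosen plan puts its risk in a catalytic step whose selectivity is steric.

Alternative 3: The O4–C6 bond of ring D is cut together with a C1–I bond that stands in for O3. Ring D comes from 3,5-dimethoxybenzyne, generated from the silyl triflate A9, and ring E from the potassium phenoxide A10 (the salt of 1). In the forward step a fluoride source would release the aryne. A10 would add at the aryne carbon remote from the adjacent methoxy group, because the inductively withdrawing ortho oxygen distorts the aryne and stabilises the carbanion next to it. A positive-iodine donor such as iodopentafluorobenzene A12 would then trap the aryl anion and give the iodide A11, ready for an Ullmann coupling to ring C.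
- In its favour: a hindered diaryl ether forms under mild conditions with no activating group and no Baeyer–Villiger step. Ring D arrives fully oxygenated, and two adjacent bonds are made in one operation.
- Against it here: the aryl anion is protonated by any proton source faster than it is iodinated. The iodine donor can iodinate or oxidise the very electron-rich A10 before the aryne forms. A9 needs several steps. The later Ullmann coupling must occur at an iodide flanked by a methoxy and an aryloxy group. Only one of the four ether bonds is made.
- Comparison: on structure it is the equal or the better of the chosen plan for ring D alone, since that ring needs no late oxidation, and its regiocontrol by aryne distortion is as well founded as steric control in borylation. On mechanism its three-component trapping has more competing channels than SNAr followed by Baeyer–Villiger oxidation. In step count the preparation of A9 and the remaining three ether bonds would put the total above nine.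

Key step: step 8

Remark: C3–H and C5–H of rings B and D have one ortho oxygen neighbour, not two, and the selectivity argument counts them so; the structures of 14 and 16 need no other correction. Assumption: 1, 2, 6 and 13 are purchased, and each Baeyer–Villiger oxidation and the methanolysis of its formate are run in one flask and counted as one step.

**Route**

Step 1
Reactants: 1 2,4,6-trimethoxyphenol; 2 2-fluoro-6-methoxybenzaldehyde
Product: 3 2-methoxy-6-(2,4,6-trimethoxyphenoxy)benzaldehyde
Conditions: K2CO3, DMF, 100 °C, Ar
Reagents that add atoms: none
Why: SNAr by addition–elimination; the ortho formyl group stabilises the Meisenheimer anion and fluoride is the fastest leaving group when addition is rate-limiting. The methoxy group of 2 is meta to the reacting carbon and does not oppose the attack, and argon protects the oxidisable phenoxide of 1.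

Step 2
Reactants: 3 2-methoxy-6-(2,4,6-trimethoxyphenoxy)benzaldehyde
Product: 5 2-methoxy-6-(2,4,6-trimethoxyphenoxy)phenol, via aryl formate 4 (not isolated)
Conditions: mCPBA, CH2Cl2, 0 °C to rt; aq. Na2S2O3 wash; then K2CO3, MeOH, rt
Reagents that add atoms: mCPBA, OOC(=O)c1cccc(Cl)c1
Why: Baeyer–Villiger (Dakin-type) oxidation; in the Criegee adduct the aryl group with two ortho oxygens migrates in preference to hydride and gives the formate, which methanolysis cleaves. Removing excess peracid before the phenol is set free protects the electron-rich product.

Step 3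
Reactants: 5 2-methoxy-6-(2,4,6-trimethoxyphenoxy)phenol; 6 4-fluoro-2,6-dimethoxybenzaldehyde
Product: 7 2,6-dimethoxy-4-[2-methoxy-6-(2,4,6-trimethoxyphenoxy)phenoxy]benzaldehyde
Conditions: Cs2CO3, DMSO, 110 °C, Ar
Reagents that add atoms: none
Why: SNAr para to the formyl group; the two methoxy groups of 6 are meta to the fluorine-bearing carbon, so they do not destabilise the anionic σ-complex by resonance, though they weaken the aldehyde as an acceptor. The caesium phenoxide in DMSO supplies the extra nucleophilicity that the hindered phenol 5 needs.

Step 4
Reactants: 7 2,6-dimethoxy-4-[2-methoxy-6-(2,4,6-trimethoxyphenoxy)phenoxy]benzaldehyde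
Product: 9 2,6-dimethoxy-4-[2-methoxy-6-(2,4,6-trimethoxyphenoxy)phenoxy]phenol, via aryl formate 8 (not isolated)
Conditions: mCPBA, CH2Cl2, 0 °C to rt; aq. Na2S2O3 wash; then K2CO3, MeOH, rt, Ar
Reagents that add atoms: mCPBA, OOC(=O)c1cccc(Cl)c1
Why: Baeyer–Villiger oxidation of a 2,4,6-trioxygenated benzaldehyde, the substitution pattern with the highest aryl migratory aptitude, followed by formate methanolysis. The phenol is released only after the oxidant is gone, which guards the 4-aryloxy-2,6-dimethoxyphenol against quinone formation.

Step 5
Reactants: 9 2,6-dimethoxy-4-[2-methoxy-6-(2,4,6-trimethoxyphenoxy)phenoxy]phenol; 2 2-fluoro-6-methoxybenzaldehyde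
Product: 10 2-{2,6-dimethoxy-4-[2-methoxy-6-(2,4,6-trimethoxyphenoxy)phenoxy]phenoxy}-6-methoxybenzaldehyde
Conditions: Cs2CO3, DMSO, 100 °C, Ar
Reagents that add atoms: none
Why: SNAr ortho to the formyl group as in step 1. The nucleophile is a 2,6-dimethoxyphenoxide, whose oxygen remains accessible because the flanking methoxy groups can turn away.

Step 6
Reactants: 10 2-{2,6-dimethoxy-4-[2-methoxy-6-(2,4,6-trimethoxyphenoxy)phenoxy]phenoxy}-6-methoxybenzaldehyde
Product: 12 2-{2,6-dimethoxy-4-[2-methoxy-6-(2,4,6-trimethoxyphenoxy)phenoxy]phenoxy}-6-methoxyphenol, via aryl formate 11 (not isolated)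
Conditions: mCPBA, CH2Cl2, 0 °C to rt; aq. Na2S2O3 wash; then K2CO3, MeOH, rt
Reagents that add atoms: mCPBA, OOC(=O)c1cccc(Cl)c1
Why: Baeyer–Villiger oxidation and formate methanolysis as in step 2; the aldehyde is the only group that reacts quickly with the peracid at this temperature.

Step 7
Reactants: 12 2-{2,6-dimethoxy-4-[2-methoxy-6-(2,4,6-trimethoxyphenoxy)phenoxy]phenoxy}-6-methoxyphenol; 13 3,5-dimethoxyphenylboronic acid
Product: 14 2-(3,5-dimethoxyphenoxy)-1-{2,6-dimethoxy-4-[2-methoxy-6-(2,4,6-trimethoxyphenoxy)phenoxy]phenoxy}-3-methoxybenzene
Conditions: Cu(OAc)2, pyridine, 4 Å MS, CH2Cl2, air, rt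
Reagents that add atoms: none
Why: Chan–Lam O-arylation; the aryl group passes from boron to a divalent copper phenoxide, oxidation gives a trivalent copper aryl phenoxide, and C–O reductive elimination forms the ether. Phenols with two ortho substituents are within the known scope, and the boronic acid, which has no ortho substituent, is used in excess.

Step 8
Reactants: 14 2-(3,5-dimethoxyphenoxy)-1-{2,6-dimethoxy-4-[2-methoxy-6-(2,4,6-trimethoxyphenoxy)phenoxy]phenoxy}-3-methoxybenzene
Product: 16 4-(3,5-dimethoxyphenoxy)-3-{4-[4-hydroxy-2-methoxy-6-(2,4,6-trimethoxyphenoxy)phenoxy]-2,6-dimethoxyphenoxy}-5-methoxyphenol, via bis(pinacolboronate) 15 (not isolated)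
Conditions: [Ir(OMe)(cod)]2 (cat.), dtbpy (cat.), B2pin2 (excess), THF, 80 °C; then aq. H2O2, NaOH, THF, 0 °C; Na2S2O3 quench
Reagents that add atoms: hydrogen peroxide, OO (the two hydroxyl oxygens of 16); bis(pinacolato)diboron, CC1(C)OB(OC1(C)C)B1OC(C)(C)C(C)(C)O1 (the boryl groups of 15 only)
Why: [Ir(OMe)(cod)]2, dtbpy and B2pin2 should form the 16-electron tris(boryl) complex (dtbpy)Ir(Bpin)3 of trivalent iridium, which cleaves an aryl C–H bond by oxidative addition to a pentavalent iridium aryl hydride; C–B reductive elimination releases the arylboronate and B2pin2 restores the tris(boryl) species with loss of HBpin. The closest known reaction type is the sterically governed iridium-catalysed borylation of 1,2,3-trisubstituted benzenes at C5, run in one pot with oxidation of the boronate to the phenol. The crowded metal centre avoids C–H bonds with an ortho substituent: of the thirteen aromatic C–H bonds of 14, seven (rings A, C and E) lie between two oxygens and four (C3 and C5 of rings B and D) next to one, so only C4–H of rings B and D is open, and the sp3 C–H bonds of the methoxy groups are not attacked by this catalyst. Once a ring is borylated, its C3–H and C5–H are flanked on both sides, so a second borylation of the same ring is shut off, and the two rings react independently, so excess B2pin2 can drive both sites to completion. In the second stage hydroperoxide adds to boron and the aryl group shifts from boron to oxygen at the same carbon, so each C–B bond becomes a C–O bond without change of position, and hydrolysis of the borate gives the phenol. No ring is closed and no stereocentre is formed. The oxidation needs only chemoselectivity for boron; the absence of any free phenol or aldehyde in 14 and a cold, short exposure with reductive quench protect the new 4-aryloxyphenol units.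

Step 9
Reactants: 16 4-(3,5-dimethoxyphenoxy)-3-{4-[4-hydroxy-2-methoxy-6-(2,4,6-trimethoxyphenoxy)phenoxy]-2,6-dimethoxyphenoxy}-5-methoxyphenol
Product: 17 4-(3,5-dihydroxyphenoxy)-5-{4-[2,4-dihydroxy-6-(2,4,6-trihydroxyphenoxy)phenoxy]-2,6-dihydroxyphenoxy}benzene-1,3-diol
Conditions: BBr3 (large excess), CH2Cl2, −78 °C to rt, Ar; then MeOH, degassed H2O, 0 °C
Reagents that add atoms: none
Why: Lewis acid ether cleavage; boron binds each methoxy oxygen and bromide attacks the methyl carbon in an SN2 step, and the aryl borates are hydrolysed on work-up. Diaryl ethers offer no sp3 carbon and stay intact, and the acidic, oxygen-free work-up suits the air-sensitive polyphenol.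

**Compound list**

1 | 2,4,6-trimethoxyphenol | COc1cc(OC)c(O)c(OC)c1 | starting material
2 | 2-fluoro-6-methoxybenzaldehyde | COc1cccc(F)c1C=O | starting material
3 | 2-methoxy-6-(2,4,6-trimethoxyphenoxy)benzaldehyde | COc1cc(OC)c(Oc2cccc(OC)c2C=O)c(OC)c1 | intermediate
4 | 2-methoxy-6-(2,4,6-trimethoxyphenoxy)phenyl formate (not isolated) | COc1cc(OC)c(Oc2cccc(OC)c2OC=O)c(OC)c1 | intermediate
5 | 2-methoxy-6-(2,4,6-trimethoxyphenoxy)phenol | COc1cc(OC)c(Oc2cccc(OC)c2O)c(OC)c1 | intermediate
6 | 4-fluoro-2,6-dimethoxybenzaldehyde | COc1cc(F)cc(OC)c1C=O | starting material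
7 | 2,6-dimethoxy-4-[2-methoxy-6-(2,4,6-trimethoxyphenoxy)phenoxy]benzaldehyde | COc1cc(OC)c(Oc2cccc(OC)c2Oc2cc(OC)c(C=O)c(OC)c2)c(OC)c1 | intermediate
8 | 2,6-dimethoxy-4-[2-methoxy-6-(2,4,6-trimethoxyphenoxy)phenoxy]phenyl formate (not isolated) | COc1cc(OC)c(Oc2cccc(OC)c2Oc2cc(OC)c(OC=O)c(OC)c2)c(OC)c1 | intermediate
9 | 2,6-dimethoxy-4-[2-methoxy-6-(2,4,6-trimethoxyphenoxy)phenoxy]phenol | COc1cc(OC)c(Oc2cccc(OC)c2Oc2cc(OC)c(O)c(OC)c2)c(OC)c1 | intermediate
10 | 2-{2,6-dimethoxy-4-[2-methoxy-6-(2,4,6-trimethoxyphenoxy)phenoxy]phenoxy}-6-methoxybenzaldehyde | COc1cc(OC)c(Oc2cccc(OC)c2Oc2cc(OC)c(Oc3cccc(OC)c3C=O)c(OC)c2)c(OC)c1 | intermediate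
11 | 2-{2,6-dimethoxy-4-[2-methoxy-6-(2,4,6-trimethoxyphenoxy)phenoxy]phenoxy}-6-methoxyphenyl formate (not isolated) | COc1cc(OC)c(Oc2cccc(OC)c2Oc2cc(OC)c(Oc3cccc(OC)c3OC=O)c(OC)c2)c(OC)c1 | intermediate
12 | 2-{2,6-dimethoxy-4-[2-methoxy-6-(2,4,6-trimethoxyphenoxy)phenoxy]phenoxy}-6-methoxyphenol | COc1cc(OC)c(Oc2cccc(OC)c2Oc2cc(OC)c(Oc3cccc(OC)c3O)c(OC)c2)c(OC)c1 | intermediate
13 | 3,5-dimethoxyphenylboronic acid | COc1cc(OC)cc(B(O)O)c1 | starting material
14 | 2-(3,5-dimethoxyphenoxy)-1-{2,6-dimethoxy-4-[2-methoxy-6-(2,4,6-trimethoxyphenoxy)phenoxy]phenoxy}-3-methoxybenzene (nonamethyl ether, rings B and D unsubstituted at C3 to C5) | COc1cc(OC)cc(Oc2c(OC)cccc2Oc2c(OC)cc(Oc3c(OC)cccc3Oc3c(OC)cc(OC)cc3OC)cc2OC)c1 | intermediate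
15 | 14 with a 4,4,5,5-tetramethyl-1,3,2-dioxaborolan-2-yl group at C4 of ring B and at C4 of ring D (not isolated) | COc1cc(OC)cc(Oc2c(OC)cc(B3OC(C)(C)C(C)(C)O3)cc2Oc2c(OC)cc(Oc3c(OC)cc(B4OC(C)(C)C(C)(C)O4)cc3Oc3c(OC)cc(OC)cc3OC)cc2OC)c1 | intermediate
16 | 4-(3,5-dimethoxyphenoxy)-3-{4-[4-hydroxy-2-methoxy-6-(2,4,6-trimethoxyphenoxy)phenoxy]-2,6-dimethoxyphenoxy}-5-methoxyphenol | COc1cc(OC)cc(Oc2c(OC)cc(O)cc2Oc2c(OC)cc(Oc3c(OC)cc(O)cc3Oc3c(OC)cc(OC)cc3OC)cc2OC)c1 | intermediate
17 | 4-(3,5-dihydroxyphenoxy)-5-{4-[2,4-dihydroxy-6-(2,4,6-trihydroxyphenoxy)phenoxy]-2,6-dihydroxyphenoxy}benzene-1,3-diol | Oc1cc(O)cc(Oc2c(O)cc(O)cc2Oc2c(O)cc(Oc3c(O)cc(O)cc3Oc3c(O)cc(O)cc3O)cc2O)c1 | target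

**Step count and risks**

Total step count: 9. Longest linear sequence: 9 steps, from 1 to 17.

Least certain steps:

Step 8 (key step). The most likely failure is incomplete second borylation: electron-rich arenes react slowly with this catalyst and the polyether may bind and slow the metal, so mono-borylated material could remain. A second risk is slow borylation next to a single oxygen at C3 or C5 of a ring that has not yet reacted. A third is oxidative degradation of the new 4-aryloxyphenol units during the peroxide stage. Fallback (sets out from 1, comes back at 15): the two positions would be marked by bromine from the start. SNAr of 1 (K2CO3, DMF) with 4-bromo-2-fluoro-6-methoxybenzaldehyde F1, in which the fluoride ortho to the formyl group leaves far faster than the bromide, would give 4-bromo-2-methoxy-6-(2,4,6-trimethoxyphenoxy)benzaldehyde F2. mCPBA and then K2CO3 in MeOH would convert it through 4-bromo-2-methoxy-6-(2,4,6-trimethoxyphenoxy)phenyl formate F3 into 4-bromo-2-methoxy-6-(2,4,6-trimethoxyphenoxy)phenol F4. SNAr of F4 with 6 would give the bromo trimer aldehyde F5, and Baeyer–Villiger oxidation through the bromo trimer formate F6 would give the bromo trimer phenol F7. A second SNAr with F1 would give the dibromo tetramer aldehyde F8, oxidised through the dibromo tetramer formate F9 to the dibromo tetramer phenol F10. Chan–Lam coupling with 13 would give the dibromo pentamer F11. Miyaura borylation of both C–Br bonds (Pd(dppf)Cl2, B2pin2, KOAc, dioxane, 90 °C) would give 15, which is oxidised to 16 as in the second stage of step 8.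

Step 3. The most likely failure is slow substitution, because the two methoxy groups beside the formyl group of 6 reduce its activating power and the phenoxide of 5 is hindered; long heating in base then invites oxidation of the phenoxide and decomposition of the aldehyde. Fallback (sets out from 5, comes back at 7): copper-catalysed Ullmann etherification of 5 with 4-bromo-2,6-dimethoxybenzaldehyde F12 (CuI, picolinic acid, K3PO4, DMSO, 90 °C), a ligand system that accepts phenols with two ortho substituents and aryl bromides bearing a para acceptor, would give 7 directly.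

Step 7. The most likely failure is slow O-arylation of the phenol 12, which has two ortho substituents, while the boronic acid is lost to protodeboronation, homocoupling and oxidation. Fallback (sets out from 12, comes back at 14): Ullmann coupling of 12 with 1-bromo-3,5-dimethoxybenzene F13 (CuI, picolinic acid, K3PO4, DMSO, 100 °C) would give 14 through oxidative addition of the aryl bromide to a monovalent copper phenoxide instead of boron-to-copper transfer.

Step 9. The most likely failures are incomplete cleavage of some of the nine methyl ethers, as partly demethylated borates precipitate from CH2Cl2, and air oxidation of 17 during isolation. Fallback (sets out from 16, comes back at 17): after the BBr3 treatment the crude polyphenol would be acetylated without isolation (Ac2O, pyridine) to the undecaacetate F14, which is stable to air and can be separated by chromatography from under-demethylated material. Acid-catalysed methanolysis (HCl in degassed MeOH, rt) would then release 17 without exposure to base.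

**Further compounds**

F1 | step 8 | 4-bromo-2-fluoro-6-methoxybenzaldehyde | COc1cc(Br)cc(F)c1C=O
F2 | step 8 | 4-bromo-2-methoxy-6-(2,4,6-trimethoxyphenoxy)benzaldehyde | COc1cc(OC)c(Oc2cc(Br)cc(OC)c2C=O)c(OC)c1
F3 | step 8 | 4-bromo-2-methoxy-6-(2,4,6-trimethoxyphenoxy)phenyl formate | COc1cc(OC)c(Oc2cc(Br)cc(OC)c2OC=O)c(OC)c1
F4 | step 8 | 4-bromo-2-methoxy-6-(2,4,6-trimethoxyphenoxy)phenol | COc1cc(OC)c(Oc2cc(Br)cc(OC)c2O)c(OC)c1
F5 | step 8 | 4-[4-bromo-2-methoxy-6-(2,4,6-trimethoxyphenoxy)phenoxy]-2,6-dimethoxybenzaldehyde (bromo trimer aldehyde) | COc1cc(OC)c(Oc2cc(Br)cc(OC)c2Oc2cc(OC)c(C=O)c(OC)c2)c(OC)c1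
F6 | step 8 | 4-[4-bromo-2-methoxy-6-(2,4,6-trimethoxyphenoxy)phenoxy]-2,6-dimethoxyphenyl formate (bromo trimer formate) | COc1cc(OC)c(Oc2cc(Br)cc(OC)c2Oc2cc(OC)c(OC=O)c(OC)c2)c(OC)c1
F7 | step 8 | 4-[4-bromo-2-methoxy-6-(2,4,6-trimethoxyphenoxy)phenoxy]-2,6-dimethoxyphenol (bromo trimer phenol) | COc1cc(OC)c(Oc2cc(Br)cc(OC)c2Oc2cc(OC)c(O)c(OC)c2)c(OC)c1
F8 | step 8 | 4-bromo-2-{4-[4-bromo-2-methoxy-6-(2,4,6-trimethoxyphenoxy)phenoxy]-2,6-dimethoxyphenoxy}-6-methoxybenzaldehyde (dibromo tetramer aldehyde) | COc1cc(OC)c(Oc2cc(Br)cc(OC)c2Oc2cc(OC)c(Oc3cc(Br)cc(OC)c3C=O)c(OC)c2)c(OC)c1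
F9 | step 8 | 4-bromo-2-{4-[4-bromo-2-methoxy-6-(2,4,6-trimethoxyphenoxy)phenoxy]-2,6-dimethoxyphenoxy}-6-methoxyphenyl formate (dibromo tetramer formate) | COc1cc(OC)c(Oc2cc(Br)cc(OC)c2Oc2cc(OC)c(Oc3cc(Br)cc(OC)c3OC=O)c(OC)c2)c(OC)c1
F10 | step 8 | 4-bromo-2-{4-[4-bromo-2-methoxy-6-(2,4,6-trimethoxyphenoxy)phenoxy]-2,6-dimethoxyphenoxy}-6-methoxyphenol (dibromo tetramer phenol) | COc1cc(OC)c(Oc2cc(Br)cc(OC)c2Oc2cc(OC)c(Oc3cc(Br)cc(OC)c3O)c(OC)c2)c(OC)c1
F11 | step 8 | 14 with bromine at C4 of ring B and at C4 of ring D (dibromo pentamer) | COc1cc(OC)cc(Oc2c(OC)cc(Br)cc2Oc2c(OC)cc(Oc3c(OC)cc(Br)cc3Oc3c(OC)cc(OC)cc3OC)cc2OC)c1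
F12 | step 3 | 4-bromo-2,6-dimethoxybenzaldehyde | COc1cc(Br)cc(OC)c1C=O
F13 | step 7 | 1-bromo-3,5-dimethoxybenzene | COc1cc(Br)cc(OC)c1
F14 | step 9 | undecaacetate of 17 | CC(=O)Oc1cc(OC(C)=O)cc(Oc2c(OC(C)=O)cc(OC(C)=O)cc2Oc2c(OC(C)=O)cc(Oc3c(OC(C)=O)cc(OC(C)=O)cc3Oc3c(OC(C)=O)cc(OC(C)=O)cc3OC(C)=O)cc2OC(C)=O)c1
A1 | alternative 1 | dimethyl 2-(tetramer aryloxy)malonate, rings A to D permethylated with O4 on the malonate carbon | COc1cc(OC)cc(Oc2c(OC)cc(OC)cc2Oc2c(OC)cc(Oc3c(OC)cc(OC)cc3OC(C(=O)OC)C(=O)OC)cc2OC)c1
A2 | alternative 1 | dimethyl 1,3-acetonedicarboxylate | COC(=O)CC(=O)CC(=O)OC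
A3 | alternative 1 | pentamer with ring E as dimethyl 5-aryloxy-2,4,6-trihydroxybenzene-1,3-dicarboxylate | COc1cc(OC)cc(Oc2c(OC)cc(OC)cc2Oc2c(OC)cc(Oc3c(OC)cc(OC)cc3Oc3c(O)c(C(=O)OC)c(O)c(C(=O)OC)c3O)cc2OC)c1
A4 | alternative 2 | [CpRu(η6-2,5-dichloro-1,3-dimethoxybenzene)]PF6 | COc1cc(Cl)cc(OC)c1Cl.[cH-]1cccc1.[Ru+2].F[P-](F)(F)(F)(F)F
A5 | alternative 2 | 2,4-dimethoxy-6-(2,4,6-trimethoxyphenoxy)phenol (D–E phenol) | COc1cc(OC)c(Oc2cc(OC)cc(OC)c2O)c(OC)c1
A6 | alternative 2 | 2-(3,5-dimethoxyphenoxy)-3,5-dimethoxyphenol (A–B phenol) | COc1cc(OC)cc(Oc2c(OC)cc(OC)cc2O)c1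
A7 | alternative 2 | cyclopentadienylruthenium hexafluorophosphate complex of the undecamethyl pentamer, metal on ring C | COc1cc(OC)cc(Oc2c(OC)cc(OC)cc2Oc2c(OC)cc(Oc3c(OC)cc(OC)cc3Oc3c(OC)cc(OC)cc3OC)cc2OC)c1.[cH-]1cccc1.[Ru+2].F[P-](F)(F)(F)(F)F
A8 | alternative 2 | undecamethyl ether of 17 | COc1cc(OC)cc(Oc2c(OC)cc(OC)cc2Oc2c(OC)cc(Oc3c(OC)cc(OC)cc3Oc3c(OC)cc(OC)cc3OC)cc2OC)c1
A9 | alternative 3 | 3,5-dimethoxy-2-(trimethylsilyl)phenyl trifluoromethanesulfonate | COc1cc(OC)c([Si](C)(C)C)c(OS(=O)(=O)C(F)(F)F)c1
A10 | alternative 3 | potassium 2,4,6-trimethoxyphenoxide | COc1cc(OC)c([O-])c(OC)c1.[K+]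
A11 | alternative 3 | 2-iodo-1,5-dimethoxy-3-(2,4,6-trimethoxyphenoxy)benzene | COc1cc(OC)c(I)c(Oc2c(OC)cc(OC)cc2OC)c1
A12 | alternative 3 | iodopentafluorobenzene | Fc1c(F)c(F)c(I)c(F)c1F
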